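## Retrosynthetic overview
1. Target ⇒ one global hydrogenolysis (8 O–Bn, the boronate, the benzylic C4–O) of the octabenzyl 3,7-digallate of a flavan-3,4-diol whose O4 and O5 are tied in a phenylboronate ring.
2. ⇒ Double esterification with tri-O-benzylgallic acid of a tricyclic boronate in which only 3-OH and 7-OH are free, so 5-OH needs no separate protecting step.
3. ⇒ Key [3+3] annulation (C4–C4a and O1–C2): phloroglucinol + PhB(OH)2 + a (2R,3S)-3-aryloxirane-2-carbaldehyde. The 1,3,2-dioxaborin ring and the pyran C ring close in the same flask.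
4. ⇒ The epoxy aldehyde comes from organocatalytic epoxidation of (E)-3,4-bis(benzyloxy)cinnamaldehyde, itself made by Wittig reaction of 3,4-bis(benzyloxy)benzaldehyde. The oxirane carries both stereocentres (C3 retained, C2 inverted).
5. Ring order: rings A, B and both galloyl rings are bought. The oxirane forms in step 2, the dioxaborin and pyran form together in step 3, and the dioxaborin is removed in the last step.

Assumption: the target is the (2R,3S) compound encoded by the SMILES. C4 in 6, 7, 10 and 11 is drawn as the expected 4R (3,4-trans) epimer, and this centre is erased in the last step.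

## Route

Step 1
Reactants: 1 3,4-bis(benzyloxy)benzaldehyde; 2 (triphenylphosphoranylidene)acetaldehyde
Product: 3 (E)-3-[3,4-bis(benzyloxy)phenyl]prop-2-enal
Conditions: 2 (1.05 equiv), PhMe, 90 °C, 16 h
Reagents that add atoms: none
Why: Wittig olefination with a stabilised formyl ylide gives the E-enal, and keeping the ylide near 1 equiv limits vinylogous over-homologation.

Step 2
Reactants: 3 (E)-3-[3,4-bis(benzyloxy)phenyl]prop-2-enal
Product: 4 (2R,3S)-3-[3,4-bis(benzyloxy)phenyl]oxirane-2-carbaldehyde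
Conditions: (R)-2-{bis[3,5-bis(trifluoromethyl)phenyl](trimethylsilyloxy)methyl}pyrrolidine (10 mol %), 35% aq H2O2 (1.3 equiv), CH2Cl2, rt; short plug of Et3N-deactivated silica
Reagents that add atoms: hydrogen peroxide OO
Why: Jørgensen organocatalytic (iminium–enamine, Weitz–Scheffer-type) epoxidation, in which the C(Ar)2OTMS group of the (R)-catalyst blocks the Cβ Si face of the E,s-trans iminium ion, hydroperoxide adds to the Re face and the enamine closes onto O–O from the same side, giving the trans (2R,3S) oxirane that holds both future stereocentres (the (S)-catalyst gives the antipode).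

Step 3
Reactants: 4 (2R,3S)-3-[3,4-bis(benzyloxy)phenyl]oxirane-2-carbaldehyde; 5 phloroglucinol
Product: 7 (2R,3S,4R)-2-[3,4-bis(benzyloxy)phenyl]chromane-3,4,5,7-tetrol 4,5-O-phenylboronate (3-OH/7-OH free), via benzodioxaborin epoxide 6 (not isolated)
Conditions: 5 (2 equiv), PhB(OH)2 (1.1 equiv), EtCO2H (10 mol %), 4 Å MS, THF–PhMe 1:3, 60 °C, 4 added over 2 h
Reagents that add atoms: phenylboronic acid OB(O)c1ccccc1
Why: Proposed new method: PhB(OH)2 esterifies one OH of C3-symmetric phloroglucinol, binds the formyl oxygen and delivers the ortho carbon through a closed six-membered transition state to give 6 (closest known type: boronic-acid-templated ortho-hydroxyalkylation of phenols with aldehydes to 2-phenyl-4H-1,3,2-benzodioxaborins, which phloroglucinol is known to undergo); once the electron-withdrawing CHO has become a borylated carbinol, the p-benzyloxy-stabilised oxirane is opened 6-endo-tet at its benzylic (distal) carbon by the second ortho OH with inversion (closest known types: Lewis-acid-directed distal opening of 2,3-epoxy alcohols and acid-promoted cyclisation of 2-(3-aryloxiranylmethyl)phenols to flavan-3-ols), so C3 keeps its C–O bond (S), C2 becomes R (an SN1-like leak also gives the equatorial, trans aryl), and reversible C4–O ionisation funnels C4 to the all-equatorial 4R epimer, whose trans-3,4-diol cannot take the boron away from O4/O5.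

Step 4
Reactants: 7 (2R,3S,4R)-2-[3,4-bis(benzyloxy)phenyl]chromane-3,4,5,7-tetrol 4,5-O-phenylboronate; 8 3,4,5-tris(benzyloxy)benzoic acid
Product: 10 (2R,3S,4R)-2-[3,4-bis(benzyloxy)phenyl]chromane-3,4,5,7-tetrol 4,5-O-phenylboronate 3,7-bis[3,4,5-tris(benzyloxy)benzoate], via O-acylisourea 9 (not isolated)
Conditions: 8 (2.6 equiv), DCC (2.8 equiv), DMAP (0.4 equiv), dry CH2Cl2, 0 °C → rt, 24 h
Reagents that add atoms: none
Why: Steglich esterification, in which the boronate ring masks O4 and O5 so that the 7-phenol and the 3-carbinol are the only nucleophiles left, both are acylated under anhydrous, near-neutral conditions that the dioxaborin tolerates, and no stereocentre is touched.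

Step 5
Reactants: 10 (2R,3S,4R)-2-[3,4-bis(benzyloxy)phenyl]chromane-3,4,5,7-tetrol 4,5-O-phenylboronate 3,7-bis[3,4,5-tris(benzyloxy)benzoate]
Product: 12 target, via flavan-4,5-diol 11 (not isolated)
Conditions: H2 (1 atm), 20% Pd(OH)2/C, THF–H2O–AcOH 8:1:1, rt, 16 h; boronic acid removed on a diol resin
Reagents that add atoms: none
Why: Catalytic hydrogenolysis, in which aqueous acid first hydrolyses the boronate to 11, whose C4–OH sits next to a free ortho phenol and leaves via an o-quinone methide that Pd/H2 saturates (the classical leucoanthocyanidin-to-catechin reduction), while the eight benzyl ethers fall, both gallate esters survive, and C2 and C3 are not involved.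

## Compound list
1 | 3,4-bis(benzyloxy)benzaldehyde | O=Cc1ccc(OCc2ccccc2)c(OCc2ccccc2)c1 | starting material
2 | (triphenylphosphoranylidene)acetaldehyde | O=CC=P(c1ccccc1)(c1ccccc1)c1ccccc1 | starting material
3 | (E)-3-[3,4-bis(benzyloxy)phenyl]prop-2-enal | O=C/C=C/c1ccc(OCc2ccccc2)c(OCc2ccccc2)c1 | intermediate
4 | (2R,3S)-3-[3,4-bis(benzyloxy)phenyl]oxirane-2-carbaldehyde (trans) | O=C[C@@H]1O[C@H]1c1ccc(OCc2ccccc2)c(OCc2ccccc2)c1 | intermediate
5 | phloroglucinol (benzene-1,3,5-triol) | Oc1cc(O)cc(O)c1 | starting material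
6 | (4R)-4-{(2S,3S)-3-[3,4-bis(benzyloxy)phenyl]oxiran-2-yl}-2-phenyl-4H-1,3,2-benzodioxaborinine-5,7-diol | Oc1cc(O)c2c(c1)OB(c1ccccc1)O[C@H]2[C@@H]1O[C@H]1c1ccc(OCc2ccccc2)c(OCc2ccccc2)c1 | intermediate (not isolated)
7 | (2R,3S,4R)-2-[3,4-bis(benzyloxy)phenyl]chromane-3,4,5,7-tetrol 4,5-O-phenylboronate; the O4–B(Ph)–O5 six-membered ring is peri-fused to rings A and C, the compound is 2,3-trans-3,4-trans, and 3-OH and 7-OH are free | Oc1cc2OB(c3ccccc3)O[C@H]4[C@H](O)[C@@H](c3ccc(OCc5ccccc5)c(OCc5ccccc5)c3)Oc(c1)c24 | intermediate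
8 | 3,4,5-tris(benzyloxy)benzoic acid | OC(=O)c1cc(OCc2ccccc2)c(OCc2ccccc2)c(OCc2ccccc2)c1 | starting material
9 | O-[3,4,5-tris(benzyloxy)benzoyl]-N,N'-dicyclohexylisourea | O=C(OC(=NC1CCCCC1)NC1CCCCC1)c1cc(OCc2ccccc2)c(OCc2ccccc2)c(OCc2ccccc2)c1 | intermediate (not isolated)
10 | compound 7 esterified at O3 and O7 with 3,4,5-tris(benzyloxy)benzoyl, (2R,3S,4R), boronate ring intact | O=C(Oc1cc2OB(c3ccccc3)O[C@H]4[C@H](OC(=O)c3cc(OCc5ccccc5)c(OCc5ccccc5)c(OCc5ccccc5)c3)[C@@H](c3ccc(OCc5ccccc5)c(OCc5ccccc5)c3)Oc(c1)c24)c1cc(OCc2ccccc2)c(OCc2ccccc2)c(OCc2ccccc2)c1 | intermediate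
11 | (2R,3S,4R)-2-[3,4-bis(benzyloxy)phenyl]-4,5-dihydroxychromane-3,7-diyl bis[3,4,5-tris(benzyloxy)benzoate] | O=C(Oc1cc(O)c2c(c1)O[C@H](c1ccc(OCc3ccccc3)c(OCc3ccccc3)c1)[C@@H](OC(=O)c1cc(OCc3ccccc3)c(OCc3ccccc3)c(OCc3ccccc3)c1)[C@@H]2O)c1cc(OCc2ccccc2)c(OCc2ccccc2)c(OCc2ccccc2)c1 | intermediate (not isolated)
12 | target | O=C(Oc1cc(O)c2c(c1)O[C@H](c1ccc(O)c(O)c1)[C@@H](OC(=O)c1cc(O)c(O)c(O)c1)C2)c1cc(O)c(O)c(O)c1 | target

Total step count: 5. Longest linear sequence: 5 (1 → 3 → 4 → 7 → 10 → 12).

## Steps most likely to fail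

**Risk 1, step 3.**
- Possible failures: over-condensation of phloroglucinol, capture of a C4 cation by excess phloroglucinol, premature loss of the oxirane, or boron ending up on O3/O4.
- The fallback sets out from 4 and 5 and returns at 7. It makes the bonds one at a time and closes the boron ring last.
- Treat 5 with EtMgBr (1 equiv, THF–CH2Cl2) and add 4 at −20 °C. The magnesium phenolate chelates the aldehyde and gives, by ortho-selective metal-phenolate hydroxyalkylation under non-acidic conditions, 2-{(R)-hydroxy[(2S,3S)-3-[3,4-bis(benzyloxy)phenyl]oxiran-2-yl]methyl}benzene-1,3,5-triol F1.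
- HFIP at 0 °C then triggers the 6-endo opening to (2R,3S,4R)-2-[3,4-bis(benzyloxy)phenyl]chromane-3,4,5,7-tetrol F2. C4 epimers equilibrate in dilute AcOH to the all-equatorial form.
- Condensation of this tetrol with PhB(OH)2 (PhMe, 4 Å MS) rejoins the route at 7.

**Risk 2, step 5.**
- Possible failures: sluggish C4–O cleavage, tautomerisation of the o-quinone methide to a flav-3-ene that would scramble C3, or 3→4 acyl shift after the boron is lost.
- The fallback sets out from 10 and returns at 12. It removes C4–O by ionic rather than catalytic reduction.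
- Et3SiH (3 equiv) and TFA (5 equiv) in CH2Cl2 at −20 °C ionise the benzodioxaborin C4–O bond and deliver hydride. After aqueous work-up this gives (2R,3S)-2-[3,4-bis(benzyloxy)phenyl]-5-hydroxychromane-3,7-diyl bis[3,4,5-tris(benzyloxy)benzoate] F3.
- A routine debenzylation (H2, Pd(OH)2/C, THF–MeOH) then gives 12.

**Risk 3, step 2.**
- Possible failures: the electron-rich enal forms a poorly electrophilic iminium ion, and the product is acid-sensitive.
- The fallback sets out from 3 and returns at 4. It moves the epoxidation to the alcohol oxidation level under metal control.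
- Luche reduction (NaBH4, CeCl3, MeOH, 0 °C) gives (E)-3-[3,4-bis(benzyloxy)phenyl]prop-2-en-1-ol F4.
- Sharpless asymmetric epoxidation (Ti(OiPr)4, L-(+)-diethyl tartrate, TBHP, 4 Å MS, CH2Cl2, −20 °C, basic work-up) gives [(2S,3S)-3-[3,4-bis(benzyloxy)phenyl]oxiran-2-yl]methanol F5.
- F5 is oxidised at once under Parikh–Doering conditions (SO3·pyridine, DMSO, Et3N) to 4.

## Further compounds
F1 | step 3 | 2-{(R)-hydroxy[(2S,3S)-3-[3,4-bis(benzyloxy)phenyl]oxiran-2-yl]methyl}benzene-1,3,5-triol | Oc1cc(O)c([C@@H](O)[C@@H]2O[C@H]2c2ccc(OCc3ccccc3)c(OCc3ccccc3)c2)c(O)c1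
F2 | step 3 | (2R,3S,4R)-2-[3,4-bis(benzyloxy)phenyl]chromane-3,4,5,7-tetrol | Oc1cc(O)c2c(c1)O[C@H](c1ccc(OCc3ccccc3)c(OCc3ccccc3)c1)[C@@H](O)[C@@H]2O
F3 | step 5 | (2R,3S)-2-[3,4-bis(benzyloxy)phenyl]-5-hydroxychromane-3,7-diyl bis[3,4,5-tris(benzyloxy)benzoate] | O=C(Oc1cc(O)c2c(c1)O[C@H](c1ccc(OCc3ccccc3)c(OCc3ccccc3)c1)[C@@H](OC(=O)c1cc(OCc3ccccc3)c(OCc3ccccc3)c(OCc3ccccc3)c1)C2)c1cc(OCc2ccccc2)c(OCc2ccccc2)c(OCc2ccccc2)c1
F4 | step 2 | (E)-3-[3,4-bis(benzyloxy)phenyl]prop-2-en-1-ol | OC/C=C/c1ccc(OCc2ccccc2)c(OCc2ccccc2)c1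
F5 | step 2 | [(2S,3S)-3-[3,4-bis(benzyloxy)phenyl]oxiran-2-yl]methanol | OC[C@@H]1O[C@H]1c1ccc(OCc2ccccc2)c(OCc2ccccc2)c1
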